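**Assumption:** enantiopure (S)-Trolox is purchasable, and the natural (2R) configuration is the required one. The C2 centre of the target is R, and (S)-Trolox carries the same spatial arrangement. Its CIP label flips only because the CO2H outranks C3.

## Retrosynthetic overview
- The chroman, including the C2 quaternary stereocentre, is never opened. It comes intact from (S)-Trolox (1), so the sole stereocentre is bought and never touched.
- The C3'=C4' and C7'=C8' (E)-trisubstituted alkenes are each made by a Johnson–Claisen [3,3] rearrangement of a secondary isopropenyl carbinol. This is the key bond-forming step, used twice.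
- The terminal prenyl alkene comes from Wittig isopropylidenation of an aldehyde.
- The Trolox CO2H is converted to an aldehyde and homologated to the C3' aldehyde. The phenol is carried as a TBS ether and released in the last step.

## Route

**Step 1**
Reactants: 1 (S)-Trolox; 2 methanol
Product: 3 methyl (2S)-6-hydroxy-2,5,7,8-tetramethylchromane-2-carboxylate
Conditions: MeOH, cat. H2SO4, reflux, N2
Reagents that add atoms: methanol, CO
Why: Fischer esterification acts only on the acid, and the quaternary C2 cannot epimerise.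

**Step 2**
Reactants: 3; 4 TBSOTf
Product: 5 methyl (2S)-6-(TBSO)-2,5,7,8-tetramethylchromane-2-carboxylate
Conditions: TBSOTf, 2,6-lutidine, CH2Cl2, 0 °C to rt
Reagents that add atoms: TBSOTf, CC(C)(C)[Si](C)(C)OS(=O)(=O)C(F)(F)F
Why: the phenol is flanked by two ortho methyls, so the reactive silyl triflate is used. The silyl ether survives the Grignard, DIBAL and Claisen steps.

**Step 3**
Reactants: 5
Product: 6 (2S)-6-(TBSO)-2,5,7,8-tetramethylchromane-2-carbaldehyde
Conditions: DIBAL-H (1.1 equiv), toluene, –78 °C
Reagents that add atoms: none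
Why: a hindered ester is reduced to the aldehyde at low temperature, and the α-quaternary aldehyde cannot enolise or epimerise.

**Step 4**
Reactants: 6; 7 (triphenylphosphoranylidene)acetaldehyde
Product: 8 (2S)-3-[(E)-2-formylvinyl]-type enal, (E)-3-[(2S)-6-TBSO-2,5,7,8-tetramethylchroman-2-yl]acrolein
Conditions: Ph3P=CHCHO, toluene, 90 °C
Reagents that add atoms: 7, O=CC=P(c1ccccc1)(c1ccccc1)c1ccccc1
Why: a stabilised ylide Wittig gives the E-enal and adds two carbons (C2', C3').

**Step 5**
Reactants: 8
Product: 9 3-[(2S)-6-TBSO-2,5,7,8-tetramethylchroman-2-yl]propanal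
Conditions: H2 (1 atm), 5% Pd/C, EtOAc, rt, stop at uptake of 1 equiv
Reagents that add atoms: none (H2 only)
Why: the conjugated C=C is reduced chemoselectively. No other alkene is present yet, and C2 is not involved.

**Step 6**
Reactants: 9; 10 isopropenylmagnesium bromide
Product: 11 1-[(2S)-6-TBSO-2,5,7,8-tetramethylchroman-2-yl]-4-methylpent-4-en-3-ol (C3' carbinol as an epimeric mixture)
Conditions: 10, THF, –78 to 0 °C
Reagents that add atoms: 10, C=C(C)[Mg]Br
Why: Grignard 1,2-addition gives the isopropenyl carbinol needed for the Claisen. The new carbinol centre is destroyed in Step 7, so its configuration is irrelevant.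

**Step 7 (key step)**
Reactants: 11; 12 triethyl orthoacetate
Product: 13 ethyl (E)-7-[(2R)-6-TBSO-2,5,7,8-tetramethylchroman-2-yl]-4-methylhept-4-enoate, i.e. the chain carbons C1'–C7' with the C7' ester and C3'=C4'(Me) alkene
Conditions: MeC(OEt)3 (excess), cat. EtCO2H, 140 °C, EtOH removed
Reagents that add atoms: 12, CCOC(C)(OCC)OCC
Why: the Johnson–Claisen [3,3] rearrangement proceeds through a chair transition state with the carbinol substituent equatorial, so it gives the E-trisubstituted alkene from either carbinol epimer. It forms the C5'–C6' bond and leaves C2 untouched.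

**Step 8**
Reactants: 13
Product: 14 (E)-4-methyl-7-[(2R)-6-TBSO-2,5,7,8-tetramethylchroman-2-yl]hept-4-enal (aldehyde at C7')
Conditions: DIBAL-H (1.1 equiv), CH2Cl2, –78 °C
Reagents that add atoms: none
Why: an aliphatic ethyl ester is reduced to the aldehyde at low temperature, and the trisubstituted alkene and silyl ether are inert.

**Step 9**
Reactants: 14; 10
Product: 15 secondary isopropenyl carbinol at C7' (epimeric mixture, (2R) retained)
Conditions: 10, THF, –78 to 0 °C
Reagents that add atoms: 10, C=C(C)[Mg]Br
Why: the same Grignard addition sets up the second Claisen.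

**Step 10 (key step, repeated)**
Reactants: 15; 12
Product: 16 ethyl ester with C7'=C8'(Me) (E) and the C11' ester
Conditions: MeC(OEt)3, cat. EtCO2H, 140 °C
Reagents that add atoms: 12, CCOC(C)(OCC)OCC
Why: the second Johnson–Claisen [3,3] rearrangement gives the E-alkene by the same chair transition state and adds C9'–C11'.

**Step 11**
Reactants: 16
Product: 17 C11' aldehyde
Conditions: DIBAL-H (1.1 equiv), CH2Cl2, –78 °C
Reagents that add atoms: none
Why: chemoselective ester-to-aldehyde reduction, leaving both trisubstituted alkenes intact.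

**Step 12**
Reactants: 17; 18 isopropyltriphenylphosphonium iodide
Product: 19 TBS ether of the target, (2R)-6-TBSO-tocotrienol
Conditions: 18, n-BuLi, THF, 0 °C, then 17 at –78 °C to rt
Reagents that add atoms: 18, CC(C)[P+](c1ccccc1)(c1ccccc1)c1ccccc1.[I-]
Why: Wittig reaction with the isopropylidene ylide gives the terminal prenyl alkene, which has no E/Z issue because both alkene substituents are methyl.

**Step 13**
Reactants: 19
Product: 20 target, (2R,3'E,7'E)-α-tocotrienol
Conditions: TBAF, AcOH, THF, 0 °C to rt, argon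
Reagents that add atoms: none
Why: fluoride cleaves the aryl silyl ether selectively under buffered, non-acidic conditions, leaving the chroman and the three alkenes untouched.

**Checks.** Ring, substituents and 2R centre of 20 match the target SMILES. Atom bookkeeping holds at every step. Step 5 is the only hydrogenation and comes before any chain alkene exists. C2 is quaternary and never ionised, so its configuration is retained throughout. Both chain alkenes and the terminal prenyl group are installed after the hydrogenation.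

## Compound list
1 | (2S)-6-hydroxy-2,5,7,8-tetramethylchroman-2-carboxylic acid ((S)-Trolox) | OC(=O)[C@]1(C)CCc2c(C)c(O)c(C)c(C)c2O1 | starting material
2 | methanol | CO | starting material
3 | methyl (2S)-6-hydroxy-2,5,7,8-tetramethylchromane-2-carboxylate | COC(=O)[C@]1(C)CCc2c(C)c(O)c(C)c(C)c2O1 | intermediate
4 | TBSOTf | CC(C)(C)[Si](C)(C)OS(=O)(=O)C(F)(F)F | starting material
5 | methyl (2S)-6-TBSO-2,5,7,8-tetramethylchromane-2-carboxylate | COC(=O)[C@]1(C)CCc2c(C)c(O[Si](C)(C)C(C)(C)C)c(C)c(C)c2O1 | intermediate
6 | (2S)-6-TBSO-2,5,7,8-tetramethylchromane-2-carbaldehyde | O=C[C@]1(C)CCc2c(C)c(O[Si](C)(C)C(C)(C)C)c(C)c(C)c2O1 | intermediate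
7 | (triphenylphosphoranylidene)acetaldehyde | O=CC=P(c1ccccc1)(c1ccccc1)c1ccccc1 | starting material
8 | (E)-3-[(2S)-6-TBSO-2,5,7,8-tetramethylchroman-2-yl]acrolein | O=C/C=C/[C@]1(C)CCc2c(C)c(O[Si](C)(C)C(C)(C)C)c(C)c(C)c2O1 | intermediate
9 | 3-[(2S)-6-TBSO-2,5,7,8-tetramethylchroman-2-yl]propanal | O=CCC[C@]1(C)CCc2c(C)c(O[Si](C)(C)C(C)(C)C)c(C)c(C)c2O1 | intermediate
10 | isopropenylmagnesium bromide | C=C(C)[Mg]Br | starting material
11 | 1-[(2S)-6-TBSO-chroman-2-yl]-4-methylpent-4-en-3-ol (carbinol unspecified) | C=C(C)C(O)CC[C@]1(C)CCc2c(C)c(O[Si](C)(C)C(C)(C)C)c(C)c(C)c2O1 | intermediate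
12 | triethyl orthoacetate | CCOC(C)(OCC)OCC | starting material
13 | ethyl (E)-4-methyl-7-[(2R)-6-TBSO-chroman-2-yl]hept-4-enoate | CCOC(=O)CC/C(C)=C/CC[C@]1(C)CCc2c(C)c(O[Si](C)(C)C(C)(C)C)c(C)c(C)c2O1 | intermediate
14 | (E)-4-methyl-7-[(2R)-6-TBSO-chroman-2-yl]hept-4-enal | O=CCC/C(C)=C/CC[C@]1(C)CCc2c(C)c(O[Si](C)(C)C(C)(C)C)c(C)c(C)c2O1 | intermediate
15 | C7' isopropenyl carbinol (epimeric mixture) | C=C(C)C(O)CC/C(C)=C/CC[C@]1(C)CCc2c(C)c(O[Si](C)(C)C(C)(C)C)c(C)c(C)c2O1 | intermediate
16 | ethyl (4E,8E)-ester, C11' | CCOC(=O)CC/C(C)=C/CC/C(C)=C/CC[C@]1(C)CCc2c(C)c(O[Si](C)(C)C(C)(C)C)c(C)c(C)c2O1 | intermediate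
17 | (4E,8E)-aldehyde, C11' | O=CCC/C(C)=C/CC/C(C)=C/CC[C@]1(C)CCc2c(C)c(O[Si](C)(C)C(C)(C)C)c(C)c(C)c2O1 | intermediate
18 | isopropyltriphenylphosphonium iodide | CC(C)[P+](c1ccccc1)(c1ccccc1)c1ccccc1.[I-] | starting material
19 | (2R)-6-TBSO-α-tocotrienol | CC(C)=CCC/C(C)=C/CC/C(C)=C/CC[C@]1(C)CCc2c(C)c(O[Si](C)(C)C(C)(C)C)c(C)c(C)c2O1 | intermediate
20 | (2R,3'E,7'E)-α-tocotrienol | CC(C)=CCC/C(C)=C/CC/C(C)=C/CC[C@]1(C)CCc2c(C)c(O)c(C)c(C)c2O1 | target

## Totals
Total steps: 13. Longest linear sequence: 13 (every step is linear from 1).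

## Three steps most likely to fail
1. **Step 5 (selective hydrogenation).** The enal is an allylic tertiary aryl ether, so Pd/C may cause hydrogenolysis of the C–O bond or over-reduction of the aldehyde. Fallback: Wittig methylenation of 6 (Ph3P=CH2) to the 2-vinylchroman, then linear-selective Rh-catalysed hydroformylation (CO/H2) to give 9.
2. **Steps 7 and 10 (Johnson–Claisen at 140 °C with acid).** Thermal acid may desilylate the aryl ether or give E/Z leakage. Fallback: Eschenmoser–Claisen with Me2NC(OMe)2CH3 in refluxing xylene (no acid) to give the amide, then reduction of the amide to the aldehyde with Schwartz's reagent or LiAlH(OEt)3.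
3. **Steps 3, 8 and 11 (DIBAL ester to aldehyde).** Over-reduction to the alcohol is the main risk. Fallback: full reduction with LiAlH4 to the alcohol, then Dess–Martin oxidation to the aldehyde.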